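**Plan**

- Cuts, in retrosynthetic order: the two aryl benzyl ethers; the C6 methyl group (back to a formyl carbon) and the C2=C3 double bond (back to a C2 formyl group that is excised), these two carbons being the ends of an etheno bridge between C2 and C6; the C4–CH2 bond (Michael addition); C2–C3 and C5–C6 together.
- Enabling feature: O1 with its neighbours C2 and C6 is the C2–O–C5 unit of furan, and C3 (with its ester)–C4–C5 (with CH2O) is the three-carbon unit of a vinylcarbene. The dihydropyran is therefore the oxygen-containing six-membered ring of an 8-oxabicyclo[3.2.1]octadiene made by dearomatizing [4+3] annulation, with furan C3/C4 as a temporary two-carbon tether.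
- Forward order: vinyl diazo ester (3 steps) → [4+3] builds the pyran ring inside the bicycle → Michael addition installs the side chain as the finished hydroxytyrosol ester → ozonolysis cuts the tether and the freed C5 hydroxymethyl traps the C6 formyl as a lactol → Baeyer–Villiger/elimination removes the C2 formyl carbon and creates C2=C3 → the lactol carbon is reduced to the methyl group → debenzylation.
- Stereochemistry: absolute configuration from the chiral dirhodium catalyst (bridgehead = C6); C5 from the E vinyl geometry through the boat Cope transition state; C4 from exo-face Michael addition trans to the C5 group; the cis C5/C6 relation is built in because the future methyl carbon is the axial bridge carbon.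

Key step: step 4

Assumption: Rh2(R-DOSP)4 is taken, by analogy with its cyclopropanation model, to give the (1R,4R,5S) cycloadduct; if the antipode forms, Rh2(S-DOSP)4 is used with nothing else changed.

Locants: bicyclic compounds use 8-oxabicyclo[3.2.1]octane numbering; ring-opened compounds use the pyran numbering of the target (O1, C2 … C6).

**Route**

Step 1
Reactants: 1 glycine methyl ester hydrochloride
Product: 2 methyl diazoacetate
Conditions: NaNO2, H2SO4 (cat.), H2O/CH2Cl2, −5 °C; used as dried CH2Cl2 solution
Reagents that add atoms: sodium nitrite, [Na+].[O-]N=O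
Why: Diazotization of an α-amino ester, in which the diazonium ion loses the acidic α-proton to give the stabilized diazo ester.

Step 2
Reactants: 2 methyl diazoacetate; 3 3-[(tert-butyldimethylsilyl)oxy]propanal
Product: 4 methyl 5-[(tert-butyldimethylsilyl)oxy]-2-diazo-3-hydroxypentanoate (racemic carbinol)
Conditions: DBU (10 mol%), MeCN, rt
Reagents that add atoms: none
Why: Amine-base-catalysed aldol-type addition of the acidic diazoacetate C–H to an aldehyde should give the β-hydroxy-α-diazo ester, whose carbinol centre is destroyed in the next step.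

Step 3
Reactants: 4 methyl 5-[(tert-butyldimethylsilyl)oxy]-2-diazo-3-hydroxypentanoate
Product: 5 methyl (E)-5-[(tert-butyldimethylsilyl)oxy]-2-diazopent-3-enoate
Conditions: POCl3, Et3N, CH2Cl2, 0 °C; used at once, kept cold
Reagents that add atoms: none
Why: Dehydration through the dichlorophosphate can only eliminate toward C4 and should give the conjugated E-vinyldiazoacetate, which is used immediately to forestall cyclization to a pyrazole.

Step 4
Reactants: 5 methyl (E)-5-[(tert-butyldimethylsilyl)oxy]-2-diazopent-3-enoate; 6 furan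
Product: 8 methyl (1R,4R,5S)-4-{[(tert-butyldimethylsilyl)oxy]methyl}-8-oxabicyclo[3.2.1]octa-2,6-diene-2-carboxylate (CH2OTBS endo, anti to the oxygen bridge), via cis-divinylcyclopropane 7 (not isolated)
Conditions: Rh2(R-DOSP)4 (1 mol%; DOSP = N-(4-dodecylphenylsulfonyl)prolinate), furan (5 equiv), hexanes, −78 °C to rt, slow addition of 5
Reagents that add atoms: none
Why: The dirhodium tetracarboxylate expels N2 from 5 to give a rhodium-bound vinylcarbene, which cyclopropanates the 2,3-bond of furan (dearomatization) with the propenyl group cis to the remaining enol-ether double bond to give 7, and 7 undergoes a Cope rearrangement through the boat transition state below room temperature, so that the carbene carbon ends up bonded to one furan α-carbon and the vinyl terminus to the other. The closest known reaction type is the tandem cyclopropanation/Cope rearrangement (formal [4+3] cycloaddition) of vinyldiazoacetates with furans and 1,3-dienes under dirhodium carboxylate catalysis. The ring closed is the seven-membered carbocycle C1–C7 and with it the six-membered oxygen ring O8–C1–C2–C3–C4–C5 (the pyran ring of the target), in a [4+3] sense through a [3,3]-sigmatropic shift. The bridgeheads C1 and C5 (C5 becomes C6 of the target) are set in the absolute sense by the chiral prolinate ligands during cyclopropanation, and C4 (C5 of the target) by the E geometry of the vinyl group, which the boat transition state turns into an endo CH2OTBS group, cis on the oxygen ring to the etheno carbon that later becomes the methyl group. The step needs cyclopropanation/Cope to win over zwitterionic opening of furan to trienes and over attack at the vinyl terminus, which the unsubstituted furan, the acceptor ester on the carbene, the E substituent at the vinyl terminus, the non-polar solvent and the low temperature should secure.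

Step 5
Reactants: 9 hydroxytyrosol [2-(3,4-dihydroxyphenyl)ethanol]
Product: 10 2-[3,4-bis(benzyloxy)phenyl]ethanol
Conditions: BnBr (2.1 equiv), K2CO3, acetone, reflux
Reagents that add atoms: benzyl bromide, BrCc1ccccc1
Why: Williamson etherification in which K2CO3 deprotonates only the phenols, so the aliphatic hydroxyl should stay free.

Step 6
Reactants: 10 2-[3,4-bis(benzyloxy)phenyl]ethanol
Product: 11 2-[3,4-bis(benzyloxy)phenyl]ethyl acetate
Conditions: Ac2O, pyridine, DMAP (cat.), CH2Cl2, rt
Reagents that add atoms: acetic anhydride, CC(=O)OC(C)=O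
Why: DMAP-catalysed acylation of a primary alcohol.

Step 7
Reactants: 8 methyl (1R,4R,5S)-4-{[(tert-butyldimethylsilyl)oxy]methyl}-8-oxabicyclo[3.2.1]octa-2,6-diene-2-carboxylate; 11 2-[3,4-bis(benzyloxy)phenyl]ethyl acetate
Product: 14 methyl (1R,3S,4R,5S)-3-(2-{2-[3,4-bis(benzyloxy)phenyl]ethoxy}-2-oxoethyl)-4-{[(tert-butyldimethylsilyl)oxy]methyl}-8-oxabicyclo[3.2.1]oct-6-ene-2-carboxylate (C2 epimer mixture), via lithium enolate of acetate 12 (not isolated), via lithium enolate of adduct 13 (not isolated)
Conditions: LiN(iPr)2, 11, THF, −78 °C; then 8, −78 °C; NH4Cl (aq.), −78 °C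
Reagents that add atoms: none
Why: Michael addition of a lithium ester enolate to the strained bicyclic enoate should occur at C3 from the exo face (side of the oxygen bridge, anti to the endo C4 substituent), as organometallic additions to 8-azabicyclo[3.2.1]oct-2-ene-2-carboxylates do, which places the side chain trans to CH2OTBS, while the C2 centre formed on protonation does not matter because it becomes sp2 later.

Step 8
Reactants: 14 methyl (1R,3S,4R,5S)-3-(2-{2-[3,4-bis(benzyloxy)phenyl]ethoxy}-2-oxoethyl)-4-{[(tert-butyldimethylsilyl)oxy]methyl}-8-oxabicyclo[3.2.1]oct-6-ene-2-carboxylate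
Product: 16 lactol aldehyde: methyl tetrahydropyran-3-carboxylate with free formyl at C2, the side chain at C4, and the C5 CH2–O closed onto the C6 formyl carbon as a cis-fused 2-hydroxytetrahydrofuran (anomer mixture, in equilibrium with its internal hemiacetal), via dialdehyde 15 (not isolated)
Conditions: O3, CH2Cl2/MeOH, −78 °C (Sudan red 7B end point); Me2S, −78 °C to rt; then HF·pyridine, THF, 0 °C
Reagents that add atoms: ozone, [O-][O+]=O
Why: Ozonolysis should cleave only the strained C6=C7 alkene (the temporary tether) to the 2,6-cis dialdehyde, and desilylation then frees the C5 hydroxymethyl, which is cis and adjacent only to the C6 formyl group and closes onto it as a five-membered lactol, so the two formyl carbons become different.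

Step 9
Reactants: 16 lactol aldehyde
Product: 18 methyl 5,6-dihydro-4H-pyran-3-carboxylate with the (4S) side chain, whose C5 CH2–O and C6 CH(OH) form the cis-fused lactol ring (anomer mixture), via anomeric formate 17 (not isolated)
Conditions: mCPBA, CH2Cl2, 0 °C to rt; then DBU, 0 °C to rt
Reagents that add atoms: none
Why: Baeyer–Villiger oxidation of the free α-alkoxy aldehyde (migration of the oxygen-bearing carbon with retention) should give the anomeric formate, from which DBU eliminates formic acid by an E1cB path through the C3 ester enolate to give the vinylogous carbonate C2=C3, while the almost fully closed lactol carbon reacts more slowly.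

Step 10
Reactants: 18 enol ether lactol
Product: 20 methyl (4S,5R,6S)-4-(2-{2-[3,4-bis(benzyloxy)phenyl]ethoxy}-2-oxoethyl)-5-(hydroxymethyl)-6-methyl-5,6-dihydro-4H-pyran-3-carboxylate, via tosylhydrazone 19 (not isolated)
Conditions: TsNHNH2, THF, rt; catecholborane, CHCl3, 0 °C; NaOAc·3H2O, rt
Reagents that add atoms: none
Why: The lactol should condense through its open hydroxy-aldehyde form to the tosylhydrazone, and catecholborane reduction followed by acetate-induced loss of sulfinate and N2 (Caglioti-type reduction) turns the former aldehyde carbon into the C6 methyl group without touching the esters or the enol ether, while the C5 hydroxymethyl is set free.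

Step 11
Reactants: 20 methyl (4S,5R,6S)-4-(2-{2-[3,4-bis(benzyloxy)phenyl]ethoxy}-2-oxoethyl)-5-(hydroxymethyl)-6-methyl-5,6-dihydro-4H-pyran-3-carboxylate
Product: 21 methyl (4S,5R,6S)-4-{2-[2-(3,4-dihydroxyphenyl)ethoxy]-2-oxoethyl}-5-(hydroxymethyl)-6-methyl-5,6-dihydro-4H-pyran-3-carboxylate
Conditions: H2 (1 atm), 10% Pd/C, EtOAc, rt; handled under argon
Reagents that add atoms: none
Why: Hydrogenolysis of the two aryl benzyl ethers under neutral conditions, with the trisubstituted push–pull enol ether expected to be hydrogenated far more slowly.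

**Compound list**

1 | glycine methyl ester hydrochloride | Cl.NCC(=O)OC | starting material
2 | methyl diazoacetate | COC(=O)C=[N+]=[N-] | intermediate
3 | 3-[(tert-butyldimethylsilyl)oxy]propanal | O=CCCO[Si](C)(C)C(C)(C)C | starting material
4 | methyl 5-[(tert-butyldimethylsilyl)oxy]-2-diazo-3-hydroxypentanoate (racemic) | COC(=O)C(=[N+]=[N-])C(O)CCO[Si](C)(C)C(C)(C)C | intermediate
5 | methyl (E)-5-[(tert-butyldimethylsilyl)oxy]-2-diazopent-3-enoate | COC(=O)C(=[N+]=[N-])/C=C/CO[Si](C)(C)C(C)(C)C | intermediate
6 | furan | c1ccoc1 | starting material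
7 | methyl (1R,5R,6R)-6-[(E)-3-{[tert-butyl(dimethyl)silyl]oxy}prop-1-en-1-yl]-2-oxabicyclo[3.1.0]hex-3-ene-6-carboxylate (propenyl on the face of the dihydrofuran ring) | COC(=O)[C@]1(/C=C/CO[Si](C)(C)C(C)(C)C)[C@H]2C=CO[C@@H]12 | intermediate
8 | methyl (1R,4R,5S)-4-{[(tert-butyldimethylsilyl)oxy]methyl}-8-oxabicyclo[3.2.1]octa-2,6-diene-2-carboxylate | COC(=O)C1=C[C@H](CO[Si](C)(C)C(C)(C)C)[C@@H]2C=C[C@H]1O2 | intermediate
9 | hydroxytyrosol, 2-(3,4-dihydroxyphenyl)ethanol | OCCc1ccc(O)c(O)c1 | starting material
10 | 2-[3,4-bis(benzyloxy)phenyl]ethanol | OCCc1ccc(OCc2ccccc2)c(OCc2ccccc2)c1 | intermediate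
11 | 2-[3,4-bis(benzyloxy)phenyl]ethyl acetate | CC(=O)OCCc1ccc(OCc2ccccc2)c(OCc2ccccc2)c1 | intermediate
12 | lithium enolate of 11 | [Li+].[O-]C(=C)OCCc1ccc(OCc2ccccc2)c(OCc2ccccc2)c1 | intermediate
13 | lithium C2 ester enolate of the Michael adduct (3S,4R; bridgeheads as in 8) | COC([O-])=C1[C@@H](CC(=O)OCCc3ccc(OCc4ccccc4)c(OCc4ccccc4)c3)[C@H](CO[Si](C)(C)C(C)(C)C)[C@@H]2C=C[C@H]1O2.[Li+] | intermediate
14 | methyl (1R,3S,4R,5S)-3-(2-{2-[3,4-bis(benzyloxy)phenyl]ethoxy}-2-oxoethyl)-4-{[(tert-butyldimethylsilyl)oxy]methyl}-8-oxabicyclo[3.2.1]oct-6-ene-2-carboxylate (C2 epimers) | COC(=O)C1[C@@H](CC(=O)OCCc3ccc(OCc4ccccc4)c(OCc4ccccc4)c3)[C@H](CO[Si](C)(C)C(C)(C)C)[C@@H]2C=C[C@H]1O2 | intermediate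
15 | methyl 4-(2-{2-[3,4-bis(benzyloxy)phenyl]ethoxy}-2-oxoethyl)-5-{[(tert-butyldimethylsilyl)oxy]methyl}-2,6-diformyltetrahydro-2H-pyran-3-carboxylate (formyl groups 2,6-cis; 5,6-cis; 4,5-trans; C3 epimers) | COC(=O)C1[C@@H](CC(=O)OCCc2ccc(OCc3ccccc3)c(OCc3ccccc3)c2)[C@H](CO[Si](C)(C)C(C)(C)C)[C@H](C=O)O[C@@H]1C=O | intermediate
16 | lactol aldehyde: as 15 without silyl group, C5 CH2–O closed onto the C6 formyl carbon (cis-fused 2-hydroxytetrahydrofuran, anomers), C2 formyl free | COC(=O)C1[C@@H](CC(=O)OCCc3ccc(OCc4ccccc4)c(OCc4ccccc4)c3)[C@@H]2COC(O)[C@@H]2O[C@@H]1C=O | intermediate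
17 | anomeric formate: as 16 with C2–O–CHO in place of C2–CHO (retention at C2) | COC(=O)C1[C@@H](CC(=O)OCCc3ccc(OCc4ccccc4)c(OCc4ccccc4)c3)[C@@H]2COC(O)[C@@H]2O[C@@H]1OC=O | intermediate
18 | enol ether lactol: methyl 5,6-dihydro-4H-pyran-3-carboxylate with (4S) side chain and cis-fused lactol ring across C5/C6 (anomers) | COC(=O)C1=CO[C@H]2C(O)OC[C@H]2[C@@H]1CC(=O)OCCc3ccc(OCc4ccccc4)c(OCc4ccccc4)c3 | intermediate
19 | tosylhydrazone of the open form of 18 (C6–CH=N–NHTs, C5–CH2OH) | COC(=O)C1=CO[C@@H](C=NNS(=O)(=O)c2ccc(C)cc2)[C@@H](CO)[C@@H]1CC(=O)OCCc3ccc(OCc4ccccc4)c(OCc4ccccc4)c3 | intermediate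
20 | methyl (4S,5R,6S)-4-(2-{2-[3,4-bis(benzyloxy)phenyl]ethoxy}-2-oxoethyl)-5-(hydroxymethyl)-6-methyl-5,6-dihydro-4H-pyran-3-carboxylate | COC(=O)C1=CO[C@@H](C)[C@@H](CO)[C@@H]1CC(=O)OCCc2ccc(OCc3ccccc3)c(OCc3ccccc3)c2 | intermediate
21 | methyl (4S,5R,6S)-4-{2-[2-(3,4-dihydroxyphenyl)ethoxy]-2-oxoethyl}-5-(hydroxymethyl)-6-methyl-5,6-dihydro-4H-pyran-3-carboxylate | COC(=O)C1=CO[C@@H](C)[C@@H](CO)[C@@H]1CC(=O)OCCc1ccc(O)c(O)c1 | target

**Count and risks**

Total steps: 11. Longest linear sequence: 9 steps (1, 2, 3, 4, 7, 8, 9, 10, 11); the side-chain branch is steps 5 and 6.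

Step 4. The carbene–furan adduct may unravel to open-chain trienes instead of closing to the cyclopropane, diazo ester 5 may cyclize to a pyrazole before it is consumed, and facial discrimination on furan may be only moderate. The fallback changes the carbene partner to a siloxyvinylcarbene and sets out from 4. Dess–Martin periodinane should oxidize 4 to methyl 5-[(tert-butyldimethylsilyl)oxy]-2-diazo-3-oxopentanoate F1. TBSOTf/Et3N should convert this into methyl (Z)-3,5-bis[(tert-butyldimethylsilyl)oxy]-2-diazopent-3-enoate F2. With furan 6 and Rh2(R-PTAD)4 in hexanes, the same cyclopropanation/Cope sequence should give methyl (1R,4R,5S)-3-[(tert-butyldimethylsilyl)oxy]-4-{[(tert-butyldimethylsilyl)oxy]methyl}-8-oxabicyclo[3.2.1]octa-2,6-diene-2-carboxylate F3. One equivalent of Et3N·3HF should cleave only the enol silyl ether to methyl (1R,4R,5S)-4-{[(tert-butyldimethylsilyl)oxy]methyl}-3-oxo-8-oxabicyclo[3.2.1]oct-6-ene-2-carboxylate F4. NaBH4 in MeOH at −20 °C should give methyl (1R,4S,5S)-4-{[(tert-butyldimethylsilyl)oxy]methyl}-3-hydroxy-8-oxabicyclo[3.2.1]oct-6-ene-2-carboxylate F5. MsCl/Et3N should give the corresponding 3-methanesulfonate F6, from which DBU eliminates by an E1cB path, and the route is rejoined at 8.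

Step 9. Peracid addition may be slow because the aldehyde sits as an internal hemiacetal, hydride instead of carbon may migrate, or the lactol carbon may be oxidized as well. The fallback excises the carbon by decarboxylation and sets out from 16. Pinnick oxidation (NaClO2, NaH2PO4, 2-methyl-2-butene, tBuOH/H2O) should give the C2 carboxylic acid of the lactol F7, the same acid that hydride migration would produce. Dehydrodecarboxylation of this α-alkoxy acid (9-mesitylacridine photocatalyst, Co(dmgH)2(py)Cl, 400 nm light, CH2Cl2) should form the α-alkoxy radical at C2 and remove the C3 hydrogen, and the route is rejoined at 18.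

Step 10. Condensation of the closed lactol with the sulfonyl hydrazide may be incomplete, the open α-alkoxy aldehyde or its hydrazone may enolize and erode C6, or the freed hydroxymethyl may lactonize onto the side-chain ester under the boron Lewis acid. The fallback goes through a thioacetal and sets out from 18. Ethanethiol with Zn(OTf)2 in CH2Cl2 should open the lactol, as in aldose mercaptal formation, to the C6 bis(ethylsulfanyl)methyl compound with free C5 hydroxymethyl F8. Radical desulfurization with nBu3SnH/AIBN in toluene at reflux should reduce the dithioacetal carbon to the methyl group, and the route is rejoined at 20.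

**Further compounds**

F1 | step 4 | methyl 5-[(tert-butyldimethylsilyl)oxy]-2-diazo-3-oxopentanoate | COC(=O)C(=[N+]=[N-])C(=O)CCO[Si](C)(C)C(C)(C)C
F2 | step 4 | methyl (Z)-3,5-bis[(tert-butyldimethylsilyl)oxy]-2-diazopent-3-enoate | COC(=O)C(=[N+]=[N-])/C(O[Si](C)(C)C(C)(C)C)=C/CO[Si](C)(C)C(C)(C)C
F3 | step 4 | methyl (1R,4R,5S)-3-[(tert-butyldimethylsilyl)oxy]-4-{[(tert-butyldimethylsilyl)oxy]methyl}-8-oxabicyclo[3.2.1]octa-2,6-diene-2-carboxylate | COC(=O)C1=C(O[Si](C)(C)C(C)(C)C)[C@H](CO[Si](C)(C)C(C)(C)C)[C@@H]2C=C[C@H]1O2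
F4 | step 4 | methyl (1R,4R,5S)-4-{[(tert-butyldimethylsilyl)oxy]methyl}-3-oxo-8-oxabicyclo[3.2.1]oct-6-ene-2-carboxylate | COC(=O)C1C(=O)[C@H](CO[Si](C)(C)C(C)(C)C)[C@@H]2C=C[C@H]1O2
F5 | step 4 | methyl (1R,4S,5S)-4-{[(tert-butyldimethylsilyl)oxy]methyl}-3-hydroxy-8-oxabicyclo[3.2.1]oct-6-ene-2-carboxylate | COC(=O)C1C(O)[C@H](CO[Si](C)(C)C(C)(C)C)[C@@H]2C=C[C@H]1O2
F6 | step 4 | methyl (1R,4R,5S)-4-{[(tert-butyldimethylsilyl)oxy]methyl}-3-[(methylsulfonyl)oxy]-8-oxabicyclo[3.2.1]oct-6-ene-2-carboxylate | COC(=O)C1C(OS(C)(=O)=O)[C@H](CO[Si](C)(C)C(C)(C)C)[C@@H]2C=C[C@H]1O2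
F7 | step 9 | C2 carboxylic acid of lactol 16 (C2–CO2H in place of C2–CHO) | COC(=O)C1[C@@H](CC(=O)OCCc3ccc(OCc4ccccc4)c(OCc4ccccc4)c3)[C@@H]2COC(O)[C@@H]2O[C@@H]1C(O)=O
F8 | step 10 | methyl (4S,5R,6R)-4-(2-{2-[3,4-bis(benzyloxy)phenyl]ethoxy}-2-oxoethyl)-6-[bis(ethylsulfanyl)methyl]-5-(hydroxymethyl)-5,6-dihydro-4H-pyran-3-carboxylate | COC(=O)C1=CO[C@@H](C(SCC)SCC)[C@@H](CO)[C@@H]1CC(=O)OCCc2ccc(OCc3ccccc3)c(OCc3ccccc3)c2
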